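**Retrosynthetic overview**

1. Numbering: ring A is the benzene ring that carries the ketone (C1'–C6'), ring B is the 4-hydroxyphenyl ring, and the side chain on C3' is C1''–C8'' (C1'' benzylic, C6'' the hydroperoxy carbon). The strategy rests on the (E)-trisubstituted C2''=C3'' alkene, whose C3'' carries a methyl group and whose C2'' is bonded to the benzylic C1''H2 on C3' of ring A.
2. Last disconnections: acid removal of three acetals; Claisen–Schmidt enone formation between the ring-A methyl ketone and a protected ring-B aldehyde; C6''–OO bond by SN2 inversion of an (S)-mesylate with a ketal-protected hydroperoxide, made before any enone exists.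
3. Key disconnection: C3''–CH3 and C1''–C2'', by methylalumination of terminal alkyne 15 and palladium-catalysed coupling of the alkenylmetal with benzylic chloride 8.
4. Alkyne 15 comes from pent-4-ynoic acid (Weinreb amide, isopropenyl Grignard, CBS reduction, silylation). Chloride 8 comes from 3-methoxyphenol by two directed ortho-lithiations.
5. No ring is formed; rings A and B are bought as 3-methoxyphenol and a protected 4-hydroxybenzaldehyde.

Key step: step 9

Remark on the chemistry: the THP acetal carbon of commercial aldehyde 25 is racemic, so 26 is carried as a pair of acetal epimers; this centre is removed in step 15 and has no bearing on the configuration of the target.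

**Route**

Step 1
Reactants: 1 3-methoxyphenol
Product: 2 1-methoxy-3-(methoxymethoxy)benzene
Conditions: NaH, MOMCl, DMF, 0 °C → rt
Reagents that add atoms: chloromethyl methyl ether (MOMCl), COCCl
Why: Williamson-type O-alkylation of the sodium phenoxide should be clean, and the MOM ether is chosen because it is the stronger of the two ortho-directing groups needed in steps 2 and 3.

Step 2
Reactants: 2 1-methoxy-3-(methoxymethoxy)benzene
Product: 4 [2-methoxy-6-(methoxymethoxy)phenyl]methanol, via aryllithium 3 (not isolated)
Conditions: n-BuLi, TMEDA, THF, 0 °C; (CH2O)n, 0 °C → rt; H2O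
Reagents that add atoms: formaldehyde (from paraformaldehyde), C=O
Why: Directed ortho-metalation should take place at the position flanked by OMe and OMOM, where both oxygens cooperate, and hydroxymethylation of aryllithium 3 then installs the future benzylic carbon C1''.

Step 3
Reactants: 4 [2-methoxy-6-(methoxymethoxy)phenyl]methanol
Product: 6 1-[3-(hydroxymethyl)-4-methoxy-2-(methoxymethoxy)phenyl]ethan-1-one, via dilithio alkoxide 5 (not isolated)
Conditions: n-BuLi (2.3 equiv), TMEDA, THF, −78 → 0 °C; MeC(O)N(OMe)Me, −78 → 0 °C; H2O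
Reagents that add atoms: N-methoxy-N-methylacetamide, CC(=O)N(C)OC
Why: After deprotonation of the hydroxyl group, a second directed ortho-metalation should occur next to the chelating OMOM group and not next to the weaker OMe director, and acylation of 5 by the Weinreb amide (Weinreb ketone synthesis) should stop at the methyl ketone because the tetrahedral chelate survives until work-up.

Step 4
Reactants: 6 1-[3-(hydroxymethyl)-4-methoxy-2-(methoxymethoxy)phenyl]ethan-1-one
Product: 8 1-[3-(chloromethyl)-4-methoxy-2-(methoxymethoxy)phenyl]ethan-1-one, via benzylic mesylate 7 (not isolated)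
Conditions: MsCl, LiCl, 2,4,6-collidine, DMF, 0 °C
Reagents that add atoms: lithium chloride, [Li+].[Cl-]; methanesulfonyl chloride, CS(=O)(=O)Cl (alternative chloride source; its sulfonyl group stays in 7 only)
Why: Collington–Meyers chlorination (mesylation, then SN2 displacement by chloride in the same flask) runs under buffered, non-acidic conditions that should leave the MOM acetal and the ketone untouched, the doubly ortho-oxygenated benzylic mesylate 7 being displaced at once.

Step 5
Reactants: 9 pent-4-ynoic acid
Product: 11 N-methoxy-N-methylpent-4-ynamide, via acyl imidazole 10 (not isolated)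
Conditions: CDI, CH2Cl2, rt; MeNH(OMe)·HCl, rt
Reagents that add atoms: N,O-dimethylhydroxylamine hydrochloride, CNOC.Cl
Why: Activation of the acid as acyl imidazole 10 and aminolysis by N,O-dimethylhydroxylamine is a standard Weinreb amide formation that tolerates the terminal alkyne.

Step 6
Reactants: 11 N-methoxy-N-methylpent-4-ynamide; 12 isopropenylmagnesium bromide
Product: 13 2-methylhept-1-en-6-yn-3-one
Conditions: 12 (2.5 equiv), THF, −20 → 0 °C; inverse quench into cold 1 M HCl
Reagents that add atoms: none
Why: In this Weinreb ketone synthesis the Grignard reagent should add once to give a magnesium chelate that collapses to the enone only on acidic quench, the excess reagent covering any deprotonation of the alkyne C–H and the acidic inverse quench keeping the liberated amine protonated so that it cannot add to the enone.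

Step 7
Reactants: 13 2-methylhept-1-en-6-yn-3-one
Product: 14 (3S)-2-methylhept-1-en-6-yn-3-ol
Conditions: (R)-Me-CBS oxazaborolidine (0.2 equiv), catecholborane, toluene, −78 °C; MeOH, then aq. NaOH wash
Reagents that add atoms: none
Why: Corey–Bakshi–Shibata reduction with catecholborane at low temperature should give 1,2-reduction without hydroboration of the alkyne, and with the α-branched isopropenyl group acting as the large substituent and the CH2CH2C≡CH chain as the small one, the (R)-configured B-methyl oxazaborolidine (from (R)-diphenylprolinol) delivers hydride to the carbonyl face that gives the (S)-carbinol.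

Step 8
Reactants: 14 (3S)-2-methylhept-1-en-6-yn-3-ol
Product: 15 tert-butyldimethyl{[(3S)-2-methylhept-1-en-6-yn-3-yl]oxy}silane
Conditions: TBSCl, imidazole, DMF, rt
Reagents that add atoms: tert-butyldimethylsilyl chloride, CC(C)(C)[Si](C)(C)Cl
Why: Imidazole-promoted silylation of the secondary alcohol proceeds with retention and gives an ether that is inert to AlMe3 and is later removed by fluoride without acid.

Step 9
Reactants: 15 tert-butyldimethyl{[(3S)-2-methylhept-1-en-6-yn-3-yl]oxy}silane; 16 trimethylaluminium; 8 1-[3-(chloromethyl)-4-methoxy-2-(methoxymethoxy)phenyl]ethan-1-one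
Product: 19 1-{3-[(2E,6S)-6-(tert-butyldimethylsilyloxy)-3,7-dimethylocta-2,7-dien-1-yl]-4-methoxy-2-(methoxymethoxy)phenyl}ethan-1-one, via alkenylalane 17 (not isolated), via alkenylzinc chloride 18 (not isolated)
Conditions: 15 (1.3 equiv), AlMe3 (2.6 equiv), Cp2ZrCl2 (0.25 equiv), ClCH2CH2Cl, rt; volatiles removed in vacuo; THF, ZnCl2 (1.3 equiv), 0 °C; 8 (1.0 equiv), Pd(PPh3)4 (5 mol%), rt; aq. Rochelle salt
Reagents that add atoms: none
Why: Cp2ZrCl2 and AlMe3 form a methylzirconocene–chloroaluminate pair that adds methyl and metal syn across the terminal alkyne of 15, methyl to the internal carbon (the future C3'') and metal to the terminal carbon (the future C2''), and exchange to aluminium gives (E)-alkenylalane 17 (Negishi zirconium-catalysed carboalumination). After free AlMe3 is pumped off, ZnCl2 moves the alkenyl group to zinc (18), zerovalent palladium from Pd(PPh3)4 inserts into the benzylic C–Cl bond of 8, and transmetalation followed by reductive elimination forms C1''–C2'' (Negishi cross-coupling of an alkenylmetal with a benzylic chloride, the reaction type used to attach polyprenyl chains to protected quinone nuclei). No ring is closed and no stereocentre is created; the only stereochemical element set is the E geometry of C2''=C3'', which follows from the syn addition and from retention of alkene configuration in transmetalation and reductive elimination, while the (S)-centre at C6'' is a remote spectator. The step needs three selectivities: reaction of the alkyne and not the 1,1-disubstituted C7''=C8'' alkene, which achiral zirconocene/AlMe3 does not carbometalate at room temperature; methyl delivery to the internal alkyne carbon, which the steric preference of terminal alkynes provides; and coupling without attack on the aryl methyl ketone or the MOM acetal, which is secured by removing free AlMe3 and coupling through the ketone-tolerant zinc species in THF. The silyl ether is inert to the alane, and the benzylic palladium intermediate has no β-hydrogen, so isomerised by-products are not expected.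

Step 10
Reactants: 19 1-{3-[(2E,6S)-6-(tert-butyldimethylsilyloxy)-3,7-dimethylocta-2,7-dien-1-yl]-4-methoxy-2-(methoxymethoxy)phenyl}ethan-1-one
Product: 20 1-{3-[(2E,6S)-6-hydroxy-3,7-dimethylocta-2,7-dien-1-yl]-4-methoxy-2-(methoxymethoxy)phenyl}ethan-1-one
Conditions: Bu4NF, THF, 0 °C → rt; H2O
Reagents that add atoms: none
Why: Fluoride-mediated desilylation cleaves only the Si–O bond, with retention at C6'', and should leave the MOM ether, the ketone and both alkenes untouched.

Step 11
Reactants: 20 1-{3-[(2E,6S)-6-hydroxy-3,7-dimethylocta-2,7-dien-1-yl]-4-methoxy-2-(methoxymethoxy)phenyl}ethan-1-one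
Product: 21 (3S,6E)-8-[3-acetyl-6-methoxy-2-(methoxymethoxy)phenyl]-2,6-dimethylocta-1,6-dien-3-yl methanesulfonate
Conditions: MsCl, Et3N, CH2Cl2, −30 °C; cold aq. NaHCO3 work-up; crude product used at once
Reagents that add atoms: methanesulfonyl chloride, CS(=O)(=O)Cl
Why: Sulfonylation of the secondary alcohol (sulfene pathway) leaves the C6''–O bond intact and so retains the S configuration, and low temperature with immediate use should limit ionisation of the allylic mesylate.

Step 12
Reactants: 22 2,3-dimethylbut-2-ene
Product: 23 2-methoxyprop-2-yl hydroperoxide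
Conditions: O3, MeOH/CH2Cl2, −78 °C; used as a solution, behind a shield
Reagents that add atoms: ozone, [O-][O+]=O; methanol, CO
Why: Ozonolysis in a participating solvent (Criegee mechanism) cleaves the alkene to acetone and acetone O-oxide, which methanol traps as the α-methoxy hydroperoxide, a ketal-protected form of hydrogen peroxide.

Step 13
Reactants: 21 (3S,6E)-8-[3-acetyl-6-methoxy-2-(methoxymethoxy)phenyl]-2,6-dimethylocta-1,6-dien-3-yl methanesulfonate; 23 2-methoxyprop-2-yl hydroperoxide
Product: 24 1-{3-[(2E,6R)-6-[(2-methoxypropan-2-yl)peroxy]-3,7-dimethylocta-2,7-dien-1-yl]-4-methoxy-2-(methoxymethoxy)phenyl}ethan-1-one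
Conditions: 23 (2 equiv), CsOH·H2O (1.5 equiv), DMF, 0 °C; then 21, 0 °C → rt
Reagents that add atoms: none
Why: SN2 alkylation of the cesium salt of 23, a strongly nucleophilic but weakly basic α-effect anion kept in excess over the hydroxide, should displace the mesylate with inversion and so turn (S)-C6'' into (R)-C6''; attack at the α-carbon and not allylic transposition is the normal course for oxygen anions on secondary α-alkylallyl electrophiles, and no enone is yet present that the peroxide anion could epoxidise.

Step 14
Reactants: 24 1-{3-[(2E,6R)-6-[(2-methoxypropan-2-yl)peroxy]-3,7-dimethylocta-2,7-dien-1-yl]-4-methoxy-2-(methoxymethoxy)phenyl}ethan-1-one; 25 4-(tetrahydro-2H-pyran-2-yloxy)benzaldehyde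
Product: 26 (2E)-1-{3-[(2E,6R)-6-[(2-methoxypropan-2-yl)peroxy]-3,7-dimethylocta-2,7-dien-1-yl]-4-methoxy-2-(methoxymethoxy)phenyl}-3-[4-(tetrahydro-2H-pyran-2-yloxy)phenyl]prop-2-en-1-one (both epimers at the THP acetal carbon)
Conditions: KOH (3 equiv), EtOH, 0 °C → rt
Reagents that add atoms: none
Why: Claisen–Schmidt condensation of the methyl ketone enolate with the non-enolisable aldehyde, followed by E1cB loss of water, should give the (E)-enone, while the perketal keeps the peroxide non-nucleophilic (no Weitz–Scheffer epoxidation) and all three acetals are stable to base.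

Step 15
Reactants: 26 (2E)-1-{3-[(2E,6R)-6-[(2-methoxypropan-2-yl)peroxy]-3,7-dimethylocta-2,7-dien-1-yl]-4-methoxy-2-(methoxymethoxy)phenyl}-3-[4-(tetrahydro-2H-pyran-2-yloxy)phenyl]prop-2-en-1-one
Product: 27 (2E)-1-{2-hydroxy-3-[(2E,6R)-6-hydroperoxy-3,7-dimethylocta-2,7-dien-1-yl]-4-methoxyphenyl}-3-(4-hydroxyphenyl)prop-2-en-1-one (CNP0163229.1)
Conditions: HCl (ca. 1 M in MeOH), THF, 0 °C → rt, stopped as soon as the MOM ether is consumed
Reagents that add atoms: none
Why: Acid-catalysed transacetalisation to methanol should remove the perketal, the THP ether and the MOM ether, the last being unusually labile because it is twisted between two ortho substituents and its cleavage is assisted by hydrogen bonding to the carbonyl group; dilute acid at or below room temperature should be too mild for Hock cleavage of the allylic hydroperoxide, chroman formation or flavanone closure, and C6'' is not touched.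

**Compound list**

1 | 3-methoxyphenol | COc1cccc(O)c1 | starting material
2 | 1-methoxy-3-(methoxymethoxy)benzene | COCOc1cccc(OC)c1 | intermediate
3 | [2-methoxy-6-(methoxymethoxy)phenyl]lithium | [Li]c1c(OC)cccc1OCOC | intermediate
4 | [2-methoxy-6-(methoxymethoxy)phenyl]methanol | COCOc1cccc(OC)c1CO | intermediate
5 | lithium [3-lithio-6-methoxy-2-(methoxymethoxy)phenyl]methanolate | [Li]OCc1c(OC)ccc([Li])c1OCOC | intermediate
6 | 1-[3-(hydroxymethyl)-4-methoxy-2-(methoxymethoxy)phenyl]ethan-1-one | CC(=O)c1ccc(OC)c(CO)c1OCOC | intermediate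
7 | [3-acetyl-6-methoxy-2-(methoxymethoxy)phenyl]methyl methanesulfonate | CC(=O)c1ccc(OC)c(COS(C)(=O)=O)c1OCOC | intermediate
8 | 1-[3-(chloromethyl)-4-methoxy-2-(methoxymethoxy)phenyl]ethan-1-one | CC(=O)c1ccc(OC)c(CCl)c1OCOC | intermediate
9 | pent-4-ynoic acid | C#CCCC(=O)O | starting material
10 | 1-(1H-imidazol-1-yl)pent-4-yn-1-one | C#CCCC(=O)n1ccnc1 | intermediate
11 | N-methoxy-N-methylpent-4-ynamide | C#CCCC(=O)N(C)OC | intermediate
12 | isopropenylmagnesium bromide | C=C(C)[Mg]Br | starting material
13 | 2-methylhept-1-en-6-yn-3-one | C#CCCC(=O)C(C)=C | intermediate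
14 | (3S)-2-methylhept-1-en-6-yn-3-ol | C#CCC[C@H](O)C(C)=C | intermediate
15 | tert-butyldimethyl{[(3S)-2-methylhept-1-en-6-yn-3-yl]oxy}silane | C#CCC[C@H](O[Si](C)(C)C(C)(C)C)C(C)=C | intermediate
16 | trimethylaluminium | C[Al](C)C | starting material
17 | [(1E,5S)-5-(tert-butyldimethylsilyloxy)-2,6-dimethylhepta-1,6-dien-1-yl]dimethylalane | C[Al](C)/C=C(\C)CC[C@H](O[Si](C)(C)C(C)(C)C)C(C)=C | intermediate
18 | chloro[(1E,5S)-5-(tert-butyldimethylsilyloxy)-2,6-dimethylhepta-1,6-dien-1-yl]zinc | Cl[Zn]/C=C(\C)CC[C@H](O[Si](C)(C)C(C)(C)C)C(C)=C | intermediate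
19 | 1-{3-[(2E,6S)-6-(tert-butyldimethylsilyloxy)-3,7-dimethylocta-2,7-dien-1-yl]-4-methoxy-2-(methoxymethoxy)phenyl}ethan-1-one | C=C(C)[C@H](CC/C(C)=C/Cc1c(OC)ccc(C(C)=O)c1OCOC)O[Si](C)(C)C(C)(C)C | intermediate
20 | 1-{3-[(2E,6S)-6-hydroxy-3,7-dimethylocta-2,7-dien-1-yl]-4-methoxy-2-(methoxymethoxy)phenyl}ethan-1-one | C=C(C)[C@H](CC/C(C)=C/Cc1c(OC)ccc(C(C)=O)c1OCOC)O | intermediate
21 | (3S,6E)-8-[3-acetyl-6-methoxy-2-(methoxymethoxy)phenyl]-2,6-dimethylocta-1,6-dien-3-yl methanesulfonate | C=C(C)[C@H](CC/C(C)=C/Cc1c(OC)ccc(C(C)=O)c1OCOC)OS(C)(=O)=O | intermediate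
22 | 2,3-dimethylbut-2-ene | CC(C)=C(C)C | starting material
23 | 2-methoxyprop-2-yl hydroperoxide | COC(C)(C)OO | intermediate
24 | 1-{3-[(2E,6R)-6-[(2-methoxypropan-2-yl)peroxy]-3,7-dimethylocta-2,7-dien-1-yl]-4-methoxy-2-(methoxymethoxy)phenyl}ethan-1-one | C=C(C)[C@@H](CC/C(C)=C/Cc1c(OC)ccc(C(C)=O)c1OCOC)OOC(C)(C)OC | intermediate
25 | 4-(tetrahydro-2H-pyran-2-yloxy)benzaldehyde (racemic) | O=Cc1ccc(OC2CCCCO2)cc1 | starting material
26 | (2E)-1-{3-[(2E,6R)-6-[(2-methoxypropan-2-yl)peroxy]-3,7-dimethylocta-2,7-dien-1-yl]-4-methoxy-2-(methoxymethoxy)phenyl}-3-[4-(tetrahydro-2H-pyran-2-yloxy)phenyl]prop-2-en-1-one | C=C(C)[C@@H](CC/C(C)=C/Cc1c(OC)ccc(C(=O)/C=C/c2ccc(OC3CCCCO3)cc2)c1OCOC)OOC(C)(C)OC | intermediate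
27 | (2E)-1-{2-hydroxy-3-[(2E,6R)-6-hydroperoxy-3,7-dimethylocta-2,7-dien-1-yl]-4-methoxyphenyl}-3-(4-hydroxyphenyl)prop-2-en-1-one | C=C(C)[C@@H](CC/C(C)=C/Cc1c(OC)ccc(C(=O)/C=C/c2ccc(O)cc2)c1O)OO | target

**Step count and risks**

Total step count: 15. Longest linear sequence: 10 steps (steps 1–4, 9–11, 13–15; the branch through steps 5–8 is equally long). Step 12 is a one-step side branch.

Steps most likely to fail:

Step 9. The one-flask sequence may fail through sluggish carboalumination of the oxygenated alkyne, through transfer of methyl or alkenyl groups from residual aluminium species to the aryl ketone, or through Lewis-acid ionisation and homocoupling of the doubly ortho-oxygenated benzylic chloride. The fallback reverses the polarity of the coupling and sets out from 15 and 8. Alkenylalane 17, made from 15 as in step 9, would be quenched with I2 in THF at −30 °C to give tert-butyl{[(3S,6E)-7-iodo-2,6-dimethylhepta-1,6-dien-3-yl]oxy}dimethylsilane F1, which can be purified. Chloride 8 would be converted with zinc dust and LiCl in THF into {[3-acetyl-6-methoxy-2-(methoxymethoxy)phenyl]methyl}zinc chloride F2, a benzylic zinc reagent that tolerates the ketone. Pd(PPh3)4-catalysed Negishi coupling of F1 with F2 in THF at room temperature would form the same C1''–C2'' bond with retention of the E geometry and comes back to the route at 19.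

Step 13. The secondary allylic sulfonate may ionise, suffer allylic transposition (SN2' attack at C8'') or eliminate to a diene, so that configurational or positional purity at C6'' is eroded. The fallback is a resolution through diastereomeric perketals; it sets out from 24 of insufficient purity and comes back to the route at 24.
- PPTS in MeOH at 0 °C would remove the perketal and give 1-{3-[(2E,6R)-6-hydroperoxy-3,7-dimethylocta-2,7-dien-1-yl]-4-methoxy-2-(methoxymethoxy)phenyl}ethan-1-one F3, still contaminated with its 6S antipode.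
- The resolving agent would be made from commercial (1R,2S)-trans-2-phenylcyclohexanol: 2-methoxypropene with catalytic PPTS gives (1R,2S)-2-phenylcyclohexyl 2-methoxyprop-2-yl ether F4, and TMSOTf/i-Pr2NEt elimination of methanol from this mixed ketal gives (1R,2S)-2-phenylcyclohexyl prop-1-en-2-yl ether F5.
- PPTS-catalysed addition of the hydroperoxide to the enol ether would give diastereomeric perketals. Chromatographic separation would give the 6R diastereomer 1-{3-[(2E,6R)-3,7-dimethyl-6-({2-[(1R,2S)-2-phenylcyclohexyloxy]propan-2-yl}peroxy)octa-2,7-dien-1-yl]-4-methoxy-2-(methoxymethoxy)phenyl}ethan-1-one F6, free of regioisomers.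
- AcOH/THF/H2O would return the hydroperoxide F3 as a single enantiomer, and 2-methoxypropene with catalytic PPTS would convert it back into 24.

Step 15. Before the 2'-O-MOM ether is fully cleaved, the acid may induce Hock-type fragmentation of the allylic hydroperoxide or cyclisation of the liberated phenol onto the C2''=C3'' alkene. The fallback removes the MOM group before the peroxide is introduced, so that the last step needs only very mild acid; it sets out from 19 and comes back to the route at 27.
- HCl in MeOH at room temperature would cleave both the MOM and the silyl ether of 19 and give 1-{2-hydroxy-3-[(2E,6S)-6-hydroxy-3,7-dimethylocta-2,7-dien-1-yl]-4-methoxyphenyl}ethan-1-one F7.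
- MsCl (1.05 equiv) with Et3N in CH2Cl2 at −40 °C should sulfonylate the secondary alcohol and spare the hydrogen-bonded, doubly flanked phenol, giving (3S,6E)-8-(3-acetyl-2-hydroxy-6-methoxyphenyl)-2,6-dimethylocta-1,6-dien-3-yl methanesulfonate F8.
- Displacement with 23 and CsOH·H2O in DMF (one extra equivalent of base for the phenol) would give, with inversion, 1-{2-hydroxy-3-[(2E,6R)-6-[(2-methoxypropan-2-yl)peroxy]-3,7-dimethylocta-2,7-dien-1-yl]-4-methoxyphenyl}ethan-1-one F9.
- Claisen–Schmidt condensation with 25 under excess KOH in EtOH would give (2E)-1-{2-hydroxy-3-[(2E,6R)-6-[(2-methoxypropan-2-yl)peroxy]-3,7-dimethylocta-2,7-dien-1-yl]-4-methoxyphenyl}-3-[4-(tetrahydro-2H-pyran-2-yloxy)phenyl]prop-2-en-1-one F10.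
- PPTS in MeOH at room temperature would remove the THP ether and the perketal and give 27.

Further compounds

F1 | step 9 | tert-butyl{[(3S,6E)-7-iodo-2,6-dimethylhepta-1,6-dien-3-yl]oxy}dimethylsilane | I/C=C(\C)CC[C@H](O[Si](C)(C)C(C)(C)C)C(C)=C
F2 | step 9 | {[3-acetyl-6-methoxy-2-(methoxymethoxy)phenyl]methyl}zinc chloride | CC(=O)c1ccc(OC)c(C[Zn]Cl)c1OCOC
F3 | step 13 | 1-{3-[(2E,6R)-6-hydroperoxy-3,7-dimethylocta-2,7-dien-1-yl]-4-methoxy-2-(methoxymethoxy)phenyl}ethan-1-one | C=C(C)[C@@H](CC/C(C)=C/Cc1c(OC)ccc(C(C)=O)c1OCOC)OO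
F4 | step 13 | (1R,2S)-2-phenylcyclohexyl 2-methoxyprop-2-yl ether | COC(C)(C)O[C@@H]1CCCC[C@H]1c1ccccc1
F5 | step 13 | (1R,2S)-2-phenylcyclohexyl prop-1-en-2-yl ether | C=C(C)O[C@@H]1CCCC[C@H]1c1ccccc1
F6 | step 13 | 1-{3-[(2E,6R)-3,7-dimethyl-6-({2-[(1R,2S)-2-phenylcyclohexyloxy]propan-2-yl}peroxy)octa-2,7-dien-1-yl]-4-methoxy-2-(methoxymethoxy)phenyl}ethan-1-one | C=C(C)[C@@H](CC/C(C)=C/Cc1c(OC)ccc(C(C)=O)c1OCOC)OOC(C)(C)O[C@@H]1CCCC[C@H]1c1ccccc1
F7 | step 15 | 1-{2-hydroxy-3-[(2E,6S)-6-hydroxy-3,7-dimethylocta-2,7-dien-1-yl]-4-methoxyphenyl}ethan-1-one | C=C(C)[C@H](CC/C(C)=C/Cc1c(OC)ccc(C(C)=O)c1O)O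
F8 | step 15 | (3S,6E)-8-(3-acetyl-2-hydroxy-6-methoxyphenyl)-2,6-dimethylocta-1,6-dien-3-yl methanesulfonate | C=C(C)[C@H](CC/C(C)=C/Cc1c(OC)ccc(C(C)=O)c1O)OS(C)(=O)=O
F9 | step 15 | 1-{2-hydroxy-3-[(2E,6R)-6-[(2-methoxypropan-2-yl)peroxy]-3,7-dimethylocta-2,7-dien-1-yl]-4-methoxyphenyl}ethan-1-one | C=C(C)[C@@H](CC/C(C)=C/Cc1c(OC)ccc(C(C)=O)c1O)OOC(C)(C)OC
F10 | step 15 | (2E)-1-{2-hydroxy-3-[(2E,6R)-6-[(2-methoxypropan-2-yl)peroxy]-3,7-dimethylocta-2,7-dien-1-yl]-4-methoxyphenyl}-3-[4-(tetrahydro-2H-pyran-2-yloxy)phenyl]prop-2-en-1-one | C=C(C)[C@@H](CC/C(C)=C/Cc1c(OC)ccc(C(=O)/C=C/c2ccc(OC3CCCCO3)cc2)c1O)OOC(C)(C)OC
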